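**Plan**
1. Retrosynthesis: the two aryl–CHO bonds and the C8=CH2 bond are cut first, then C6–C7 of the nine-membered ring, which leads back to a ten-membered sulfone with SO2 between C6 and C7. The two C–S bonds are cut to a C6 mesylate and a C7 thioacetate, and C3–C4 is cut into a chroman ketal (fragment A) and a cyclobutyl alkyne (fragment B).
2. Forward: the chroman ring comes from 5,7-dimethoxycoumarin and the cyclobutane from a Wolff ring contraction followed by C–H alkenylation. The fragments are joined at C3–C4 by alkynylation of an oxocarbenium ion, the thiacycle is closed at S–C6, SO2 extrusion leaves the nine-membered carbocycle, and demethylation, methylenation and formylation finish the route.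
3. Stereochemistry: C1' from a ligand-controlled aryl addition; C5 by kinetic protonation anti to that phenyl group; C4 by alkynyl attack anti to both. C1 comes from an alkaloid-catalysed ketene aminolysis, is relayed to C9 by cis C–H alkenylation, and is then inverted by epimerisation to the trans-cyclobutane.
4. Enabling feature: in the nine-membered ring, C6 and C7 are two adjacent, unsubstituted ring CH2 groups lying between the ring-fusion CH (C5) and C8 (the carbon bearing =CH2). A C6=C7 alkene can therefore arise from a C6–SO2–C7 bridge and be hydrogenated without trace.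

Key step: step 21

Remark: terpenoid carbons carry caryophyllane numbers (C1 and C9 cyclobutane CH, C2 and C3 chain CH2, C4 quaternary C–O, C5 ring-fusion CH, C6 and C7 CH2, C8 the =CH2-bearing carbon, C10 CH2, C11 CMe2); C1' is the benzylic CH.
Assumption: (R)-SEGPHOS (step 1) is taken to deliver the drawn enantiomer; if the sense is opposite, the mirror-image ligand is used. The alkaloid's sense of induction in step 8 is not assigned in advance.

**Fragment A**

Step 1
Reactants: 1 5,7-dimethoxycoumarin; 2 phenylboronic acid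
Product: 3 (R)-5,7-dimethoxy-4-phenylchroman-2-one
Conditions: Rh(acac)(C2H4)2 (3 mol %), (R)-SEGPHOS (3.3 mol %), 2 (5 equiv), dioxane/H2O 10:1, 60 °C
Reagents that add atoms: none
Why: Hayashi–Miyaura asymmetric conjugate addition of an arylrhodium species to the coumarin C3=C4 bond, in which the chiral bisphosphine selects the face of the unsaturated lactone and so sets C1'.

Step 2
Reactants: 3 (R)-5,7-dimethoxy-4-phenylchroman-2-one
Product: 5 (3R,4R)-3-[(benzyloxy)methyl]-5,7-dimethoxy-4-phenylchroman-2-one (3,4-trans), via lithium enolate 4 (not isolated)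
Conditions: LiN(SiMe3)2, THF, −78 °C; BnOCH2Cl, −78 → −30 °C
Reagents that add atoms: benzyl chloromethyl ether ClCOCc1ccccc1
Why: Lactone enolate alkylation with a reactive α-chloro ether installs C6 anti to the pseudoaxial 4-phenyl group, giving the trans isomer whose C5 configuration is reset in step 3.

Step 3
Reactants: 5 trans-lactone
Product: 7 (3S,4R)-3-[(benzyloxy)methyl]-5,7-dimethoxy-4-phenylchroman-2-one (3,4-cis), via lithium enolate 6 (not isolated)
Conditions: LiN(i-Pr)2, THF, −78 °C; then 2,6-di-tert-butylphenol, −78 °C; H2O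
Reagents that add atoms: none
Why: Deprotonation followed by kinetic protonation, in which the bulky proton donor approaches the planar enolate anti to the 4-phenyl group (held pseudoaxial by the peri 5-methoxy group), so that CH2OBn ends cis to phenyl and C5 is set.

Step 4
Reactants: 7 cis-lactone
Product: 8 (3S,4R)-3-[(benzyloxy)methyl]-5,7-dimethoxy-2-methylidene-4-phenylchromane
Conditions: Cp2TiMe2 (2.5 equiv), toluene, 70 °C, dark
Reagents that add atoms: dimethyltitanocene Cp2TiMe2 [Ti+4].[CH3-].[CH3-].c1cc[cH-]c1.c1cc[cH-]c1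
Why: Petasis methylenation of the lactone carbonyl by the titanium methylidene Cp2Ti=CH2 formed thermally from Cp2TiMe2, under non-basic conditions that should leave the epimerisable C5 centre untouched.

Step 5
Reactants: 8 exocyclic enol ether
Product: 9 (3S,4R)-3-[(benzyloxy)methyl]-2,5,7-trimethoxy-2-methyl-4-phenylchromane (both C2 anomers)
Conditions: MeOH, PPTS (5 mol %), CH2Cl2, 0 °C
Reagents that add atoms: methanol CO
Why: Acid-catalysed Markovnikov addition of methanol to the enol ether through the tertiary oxocarbenium ion gives the mixed ketal, capture by the alcohol being faster than loss of H-5.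

**Fragment B**

Step 6
Reactants: 10 benzyl propargyl ether
Product: 11 benzyl 2-iodoallyl ether
Conditions: NaI, Me3SiCl, H2O, MeCN, rt
Reagents that add atoms: sodium iodide [Na+].[I-]
Why: Markovnikov hydroiodination of the terminal alkyne by hydrogen iodide generated in the flask gives the 2-iodoalkene.

Step 7
Reactants: 12 2,2-dimethylcyclopentanone
Product: 14 5-diazo-2,2-dimethylcyclopentan-1-one, via trifluoroacetyl ketone 13 (not isolated)
Conditions: LiN(SiMe3)2, THF, −78 °C; CF3CO2CH2CF3; then MsN3, Et3N, H2O, MeCN, rt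
Reagents that add atoms: methanesulfonyl azide CS(=O)(=O)N=[N+]=[N-]
Why: Detrifluoroacetylative diazo transfer, in which the only enolisable position is C-acylated and the activated 1,3-dicarbonyl accepts the diazo group with loss of the trifluoroacetyl unit.

Step 8
Reactants: 14 5-diazo-2,2-dimethylcyclopentan-1-one; 15 8-aminoquinoline
Product: 17 (R)-2,2-dimethyl-N-(quinolin-8-yl)cyclobutane-1-carboxamide, via cyclobutyl ketene 16 (not isolated)
Conditions: hν (254 nm), 15 (3 equiv), cinchonidine or cinchonine (10 mol %, pseudo-enantiomer chosen for the configuration of 17), THF, rt; recrystallisation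
Reagents that add atoms: none
Why: Photochemical Wolff rearrangement contracts the ring to a ketene, and amine addition followed by alkaloid-mediated enantioselective proton transfer sets the α-stereocentre (the future C1), with crystallisation available to raise enantiopurity.

Step 9
Reactants: 17 (R)-amide; 11 benzyl 2-iodoallyl ether
Product: 18 (1R,4R)-4-[3-(benzyloxy)prop-1-en-2-yl]-2,2-dimethyl-N-(quinolin-8-yl)cyclobutane-1-carboxamide (1,4-cis)
Conditions: Pd(OAc)2 (15 mol %), Ag2CO3 (1 equiv), 11 (3 equiv), t-BuOMe, 90 °C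
Reagents that add atoms: none
Why: Aminoquinoline-directed β-C(sp3)–H alkenylation catalysed by Pd(OAc)2 proceeds through a five-membered palladacycle and functionalises the only β-methylene, on the face cis to the amide, so the existing centre sets C9.

Step 10
Reactants: 18 cis-alkenyl amide
Product: 19 (1R,4R)-4-[3-(benzyloxy)prop-1-en-2-yl]-2,2-dimethylcyclobutane-1-carbaldehyde (cis)
Conditions: Cp2Zr(H)Cl (2.2 equiv), THF, rt; aq. NaHCO3
Reagents that add atoms: none
Why: Partial reduction of the amide by Cp2Zr(H)Cl stops at the zirconated hemiaminal, whose hydrolysis releases the aldehyde and the auxiliary, the hindered 1,1-disubstituted alkene reacting more slowly.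

Step 11
Reactants: 19 cis-aldehyde
Product: 21 (1R,2S)-1-[3-(benzyloxy)prop-1-en-2-yl]-2-ethynyl-3,3-dimethylcyclobutane (trans), via trans-aldehyde 20 (not isolated)
Conditions: K2CO3, MeOH, rt, 3 h; then dimethyl (1-diazo-2-oxopropyl)phosphonate, 0 °C → rt
Reagents that add atoms: dimethyl (1-diazo-2-oxopropyl)phosphonate COP(=O)(OC)C(=[N+]=[N-])C(C)=O
Why: Base equilibration of the enolisable aldehyde gives the more stable trans-cyclobutane (inverting C1 while C9, which carries no acidifying group, stays fixed), and Seyferth–Gilbert homologation then turns CHO into the terminal alkyne.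

Step 12
Reactants: 21 trans-alkyne
Product: 24 potassium trifluoro{[(1S,2R)-2-[3-(benzyloxy)prop-1-en-2-yl]-4,4-dimethylcyclobutyl]ethynyl}borate, via lithium acetylide 22 (not isolated), via lithium trimethoxyborate 23 (not isolated)
Conditions: n-BuLi, THF, −78 °C; B(OMe)3, −78 → −20 °C; aq. KHF2, −20 °C → rt
Reagents that add atoms: trimethyl borate COB(OC)OC; potassium hydrogen difluoride [K+].F.[F-]
Why: Borylation of the acetylide followed by fluoride exchange is the standard preparation of bench-stable potassium alkynyltrifluoroborates.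

**Fragment union and thiacycle**

Step 13
Reactants: 9 methyl ketal (fragment A); 24 potassium alkynyltrifluoroborate (fragment B)
Product: 25 (2R,3S,4R)-2-alkynyl-2-methylchromane (2-methyl, 3-CH2OBn and 4-phenyl all cis; cyclobutane as in 21)
Conditions: BF3·OEt2 (2 equiv), 24 (1.5 equiv), CH2Cl2/MeCN, −40 → 0 °C
Reagents that add atoms: none
Why: Lewis-acid-mediated C-alkynylation of a cyclic ketal through its oxocarbenium ion: BF3 ionises the ketal and unmasks the alkynyldifluoroborane, which delivers the alkynyl group to C4 on the face anti to the cis C5-CH2OBn and C1'-phenyl groups, setting the quaternary centre.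

Step 14
Reactants: 25 coupled enyne
Product: 27 α-benzyloxy ketone (C8=O, C7–OBn; alkyne retained), via vicinal diol 26 (not isolated)
Conditions: OsO4 (2 mol %), NaIO4 (4 equiv), 2,6-lutidine, dioxane/H2O 3:1, rt
Reagents that add atoms: osmium tetroxide O=[Os](=O)(=O)=O; sodium periodate [Na+].[O-]I(=O)(=O)=O
Why: Lemieux–Johnson oxidation (dihydroxylation, then periodate cleavage) turns the 1,1-disubstituted alkene into the C8 ketone, the internal alkyne being inert to OsO4 under these conditions.

Step 15
Reactants: 27 α-benzyloxy ketone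
Product: 28 keto diol (C6–OH, C7–OH, C8=O; C2–C3 saturated)
Conditions: H2 (3 atm), 10 % Pd/C, EtOAc/EtOH 1:1, rt
Reagents that add atoms: none
Why: Heterogeneous hydrogenation saturates the alkyne and hydrogenolyses both benzyl ethers in one operation, the ketone and the tertiary alkyl aryl ether being stable to these conditions.

Step 16
Reactants: 28 keto diol
Product: 29 bis(mesylate) (C6–OMs, C7–OMs)
Conditions: MsCl (2.5 equiv), i-Pr2NEt, CH2Cl2, −20 °C
Reagents that add atoms: methanesulfonyl chloride CS(=O)(=O)Cl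
Why: Sulfonylation of both primary hydroxyl groups, with a hindered amine base so that the α-keto mesylate is not displaced.

Step 17
Reactants: 29 bis(mesylate)
Product: 30 C7 thioacetate, C6 mesylate, C8 ketone
Conditions: potassium thioacetate (1.0 equiv), acetone, −20 → 0 °C
Reagents that add atoms: potassium thioacetate [K+].CC(=O)[S-]
Why: SN2 displacement occurs selectively at the α-keto mesylate, which is far more reactive than the β-branched C6 mesylate, so sulfur is placed on C7 before that carbon becomes neopentyl-like.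

Step 18
Reactants: 30 thioacetate ketone
Product: 31 C8 ethylene ketal (C7–SAc, C6–OMs)
Conditions: (Me3SiOCH2)2, Me3SiOTf (10 mol %), CH2Cl2, −78 → −20 °C
Reagents that add atoms: 1,2-bis(trimethylsilyloxy)ethane C[Si](C)(C)OCCO[Si](C)(C)C
Why: Aprotic silyl-triflate-catalysed ketalisation with the bis-silyl ether of ethylene glycol protects the hindered ketone at low temperature without touching mesylate or thioester, the trans C9 configuration being the stable one.

Step 19
Reactants: 31 ketal thioacetate mesylate
Product: 33 ten-membered cyclic sulfide (S between C6 and C7; C8 ketal), via thiol 32 (not isolated)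
Conditions: Cs2CO3 (3 equiv), degassed MeOH/THF 1:1, slow addition to 0.002 M, 40 °C
Reagents that add atoms: none
Why: Methanolysis of the thioester frees the C7 thiolate, which closes the ten-membered ring by intramolecular SN2 displacement of the C6 mesylate (thioether macrocyclisation at high dilution).

Step 20
Reactants: 33 cyclic sulfide
Product: 35 ten-membered sulfone (S,S-dioxide; C8 ketal), via sulfoxide 34 (not isolated)
Conditions: m-CPBA (2.3 equiv), NaHCO3, CH2Cl2, 0 °C → rt
Reagents that add atoms: m-chloroperoxybenzoic acid OOC(=O)c1cccc(Cl)c1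
Why: Twofold peracid oxidation of the sulfide gives the sulfone, the buffered medium protecting the ketal and no other oxidisable group being present.

Step 21
Reactants: 35 ten-membered sulfone
Product: 38 (Z)-C6=C7 cyclononene ketal (tetracycle), via α-bromo sulfone 36 (not isolated), via episulfone 37 (not isolated)
Conditions: CBr2F2, KOH/Al2O3, t-BuOH/CH2Cl2, 0 °C → rt
Reagents that add atoms: none
Why: Halogenative Ramberg–Bäcklund reaction: KOH on alumina deprotonates one α-sulfonyl carbon, CBr2F2 brominates the carbanion, deprotonation at the other α-carbon (C6 or C7) displaces bromide to give the episulfone, and cheletropic loss of SO2 leaves the C6=C7 bond. The closest known reaction type is the ring contraction of medium-ring thiacycloalkane S,S-dioxides to cycloalkenes. The transient thiirane dioxide closes in a 3-exo-tet mode, so the nine-membered carbocycle arises by one-atom contraction of the ten-membered ring and not by direct end-to-end cyclisation. No stereocentre is created, and the alkene geometry (Z expected from a cis-fused episulfone in a ring of this size) does not matter because step 22 hydrogenates it. The step needs reaction only at the two sulfone α-methylenes and base stability of all five stereocentres: the C8 dioxolane removes β-keto sulfone acidity and haloform-type cleavage, C1, C5, C9 and C1' carry no acidifying group, and any β-alkoxide opening of the ketal from the C7 carbanion is reversible. CBr2F2 is preferred to CCl4 because difluorocarbene should not add to the product alkene or the electron-rich arene.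

**Endgame**

Step 22
Reactants: 38 cyclononene ketal
Product: 39 saturated ketal (C6–C7 single bond)
Conditions: H2 (1 atm), 10 % Pd/C, EtOAc, rt
Reagents that add atoms: none
Why: Heterogeneous hydrogenation of the only alkene, a cis-disubstituted ring olefin, creates no stereocentre.

Step 23
Reactants: 39 saturated ketal
Product: 40 C8 ketone (5,7-dimethoxy chroman)
Conditions: 1 M HCl, THF, rt
Reagents that add atoms: water O
Why: Acid-catalysed ketal hydrolysis, under which the tertiary alkyl aryl ether is stable and C9 remains in the thermodynamically preferred trans ring fusion.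

Step 24
Reactants: 40 dimethoxy ketone
Product: 41 5,7-dihydroxy ketone
Conditions: BBr3 (6 equiv), CH2Cl2, −78 → 0 °C; then MeOH/H2O
Reagents that add atoms: none
Why: Lewis-acid cleavage of both aryl methyl ethers is placed before methylenation, so that no acid-sensitive alkene is present while the methyl groups leave as bromomethane.

Step 25
Reactants: 41 dihydroxy ketone
Product: 42 C8-methylidene diphenol (psidial A lacking both formyl groups)
Conditions: Ph3PCH3Br (6 equiv), KOt-Bu (6 equiv), THF, 0 → 60 °C
Reagents that add atoms: methyltriphenylphosphonium bromide C[P+](c1ccccc1)(c1ccccc1)c1ccccc1.[Br-]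
Why: Wittig methylenation with excess ylide, which first converts the phenols to inert phenoxides and then olefinates the hindered ring ketone.

Step 26
Reactants: 42 methylidene diphenol
Product: 44 psidial A, via bis(iminium) salt 43 (not isolated)
Conditions: POCl3 (6 equiv), DMF, EtOAc, 0 °C → rt; then aq. NaOAc, 40 °C
Reagents that add atoms: N,N-dimethylformamide CN(C)C=O; water O
Why: Twofold Vilsmeier–Haack formylation at the two free positions of the phloroglucinol-type ring, each activated by three oxygen substituents, which should react at a temperature where the unactivated 1,1-disubstituted alkene does not.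

**Compound list**
1 | 5,7-dimethoxycoumarin | COc1cc(OC)c2ccc(=O)oc2c1 | starting material
2 | phenylboronic acid | OB(O)c1ccccc1 | starting material
3 | (R)-5,7-dimethoxy-4-phenylchroman-2-one | O=C1C[C@H](c2ccccc2)c2c(OC)cc(OC)cc2O1 | intermediate
4 | lithium enolate of 3 (not isolated) | [Li+].[O-]C1=C[C@H](c2ccccc2)c2c(OC)cc(OC)cc2O1 | intermediate
5 | (3R,4R)-3-[(benzyloxy)methyl]-5,7-dimethoxy-4-phenylchroman-2-one (trans) | O=C1[C@@H](COCc2ccccc2)[C@H](c2ccccc2)c2c(OC)cc(OC)cc2O1 | intermediate
6 | lithium enolate of 5 (not isolated) | [Li+].[O-]C1=C(COCc2ccccc2)[C@H](c2ccccc2)c2c(OC)cc(OC)cc2O1 | intermediate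
7 | (3S,4R)-3-[(benzyloxy)methyl]-5,7-dimethoxy-4-phenylchroman-2-one (cis) | O=C1[C@H](COCc2ccccc2)[C@H](c2ccccc2)c2c(OC)cc(OC)cc2O1 | intermediate
8 | (3S,4R)-3-[(benzyloxy)methyl]-5,7-dimethoxy-2-methylidene-4-phenylchromane | C=C1[C@H](COCc2ccccc2)[C@H](c2ccccc2)c2c(OC)cc(OC)cc2O1 | intermediate
9 | (3S,4R)-3-[(benzyloxy)methyl]-2,5,7-trimethoxy-2-methyl-4-phenylchromane (C2 anomers) | COC1(C)[C@H](COCc2ccccc2)[C@H](c2ccccc2)c2c(OC)cc(OC)cc2O1 | intermediate
10 | benzyl propargyl ether | C#CCOCc1ccccc1 | starting material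
11 | benzyl 2-iodoallyl ether | C=C(I)COCc1ccccc1 | intermediate
12 | 2,2-dimethylcyclopentanone | CC1(C)CCCC1=O | starting material
13 | 2,2-dimethyl-5-(trifluoroacetyl)cyclopentanone (not isolated) | CC1(C)CCC(C(=O)C(F)(F)F)C1=O | intermediate
14 | 5-diazo-2,2-dimethylcyclopentan-1-one | CC1(C)CCC(=[N+]=[N-])C1=O | intermediate
15 | 8-aminoquinoline | Nc1cccc2cccnc12 | starting material
16 | (2,2-dimethylcyclobutylidene)methanone, the ketene (not isolated) | CC1(C)CCC1=C=O | intermediate
17 | (R)-2,2-dimethyl-N-(quinolin-8-yl)cyclobutane-1-carboxamide | O=C(Nc1cccc2cccnc12)[C@@H]1CCC1(C)C | intermediate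
18 | (1R,4R)-4-[3-(benzyloxy)prop-1-en-2-yl]-2,2-dimethyl-N-(quinolin-8-yl)cyclobutane-1-carboxamide (cis) | O=C(Nc1cccc2cccnc12)[C@@H]1[C@H](C(=C)COCc2ccccc2)CC1(C)C | intermediate
19 | (1R,4R)-4-[3-(benzyloxy)prop-1-en-2-yl]-2,2-dimethylcyclobutane-1-carbaldehyde (cis) | O=C[C@@H]1[C@H](C(=C)COCc2ccccc2)CC1(C)C | intermediate
20 | (1S,4R)-4-[3-(benzyloxy)prop-1-en-2-yl]-2,2-dimethylcyclobutane-1-carbaldehyde (trans; not isolated) | O=C[C@H]1[C@H](C(=C)COCc2ccccc2)CC1(C)C | intermediate
21 | (1R,2S)-1-[3-(benzyloxy)prop-1-en-2-yl]-2-ethynyl-3,3-dimethylcyclobutane (trans) | C#C[C@H]1[C@H](C(=C)COCc2ccccc2)CC1(C)C | intermediate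
22 | lithium acetylide of 21 (not isolated) | [Li]C#C[C@H]1[C@H](C(=C)COCc2ccccc2)CC1(C)C | intermediate
23 | lithium alkynyl(trimethoxy)borate from 22 (not isolated) | [Li+].CO[B-](OC)(OC)C#C[C@H]1[C@H](C(=C)COCc2ccccc2)CC1(C)C | intermediate
24 | potassium trifluoro{[(1S,2R)-2-[3-(benzyloxy)prop-1-en-2-yl]-4,4-dimethylcyclobutyl]ethynyl}borate | [K+].F[B-](F)(F)C#C[C@H]1[C@H](C(=C)COCc2ccccc2)CC1(C)C | intermediate
25 | (2R,3S,4R)-3-[(benzyloxy)methyl]-2-{[(1S,2R)-2-[3-(benzyloxy)prop-1-en-2-yl]-4,4-dimethylcyclobutyl]ethynyl}-5,7-dimethoxy-2-methyl-4-phenylchromane (2-Me, 3-CH2OBn, 4-Ph all cis; cyclobutane trans as in 21) | O(Cc1ccccc1)C[C@@H]1[C@H](c2ccccc2)c2c(OC)cc(OC)cc2O[C@@]1(C)C#C[C@H]1[C@H](C(=C)COCc2ccccc2)CC1(C)C | intermediate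
26 | vicinal diol from 25 (C8 epimers; not isolated) | O(Cc1ccccc1)C[C@@H]1[C@H](c2ccccc2)c2c(OC)cc(OC)cc2O[C@@]1(C)C#C[C@H]1[C@H](C(O)(CO)COCc2ccccc2)CC1(C)C | intermediate
27 | α-benzyloxy ketone (C8=O, C7–OBn, C6–OBn, C2≡C3; stereocentres as in 25) | O(Cc1ccccc1)C[C@@H]1[C@H](c2ccccc2)c2c(OC)cc(OC)cc2O[C@@]1(C)C#C[C@H]1[C@H](C(=O)COCc2ccccc2)CC1(C)C | intermediate
28 | keto diol (C6–OH, C7–OH, C8=O; C2–C3 saturated) | OC[C@@H]1[C@H](c2ccccc2)c2c(OC)cc(OC)cc2O[C@@]1(C)CC[C@H]1[C@H](C(=O)CO)CC1(C)C | intermediate
29 | bis(mesylate) (C6–OMs, C7–OMs, C8=O) | CS(=O)(=O)OC[C@@H]1[C@H](c2ccccc2)c2c(OC)cc(OC)cc2O[C@@]1(C)CC[C@H]1[C@H](C(=O)COS(C)(=O)=O)CC1(C)C | intermediate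
30 | C7 thioacetate, C6 mesylate, C8 ketone | CS(=O)(=O)OC[C@@H]1[C@H](c2ccccc2)c2c(OC)cc(OC)cc2O[C@@]1(C)CC[C@H]1[C@H](C(=O)CSC(C)=O)CC1(C)C | intermediate
31 | C7 thioacetate, C6 mesylate, C8 ethylene ketal | CS(=O)(=O)OC[C@@H]1[C@H](c2ccccc2)c2c(OC)cc(OC)cc2O[C@@]1(C)CC[C@H]1[C@H](C2(CSC(C)=O)OCCO2)CC1(C)C | intermediate
32 | C7 thiol, C6 mesylate, C8 ketal (not isolated) | CS(=O)(=O)OC[C@@H]1[C@H](c2ccccc2)c2c(OC)cc(OC)cc2O[C@@]1(C)CC[C@H]1[C@H](C2(CS)OCCO2)CC1(C)C | intermediate
33 | ten-membered cyclic sulfide, C8 ketal (stereocentres as in 44) | S1C[C@@H]2[C@H](c3ccccc3)c3c(OC)cc(OC)cc3O[C@@]2(C)CC[C@H]2[C@@H](CC2(C)C)C2(C1)OCCO2 | intermediate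
34 | cyclic sulfoxide (not isolated) | O=S1C[C@@H]2[C@H](c3ccccc3)c3c(OC)cc(OC)cc3O[C@@]2(C)CC[C@H]2[C@@H](CC2(C)C)C2(C1)OCCO2 | intermediate
35 | ten-membered sulfone, C8 ketal | O=S1(=O)C[C@@H]2[C@H](c3ccccc3)c3c(OC)cc(OC)cc3O[C@@]2(C)CC[C@H]2[C@@H](CC2(C)C)C2(C1)OCCO2 | intermediate
36 | α-bromo sulfone (Br drawn at C7; the C6 isomer converges; not isolated) | O=S1(=O)C[C@@H]2[C@H](c3ccccc3)c3c(OC)cc(OC)cc3O[C@@]2(C)CC[C@H]2[C@@H](CC2(C)C)C2(C1Br)OCCO2 | intermediate
37 | episulfone (thiirane 1,1-dioxide across C6–C7; not isolated) | O=S1(=O)C2[C@@H]3[C@H](c4ccccc4)c4c(OC)cc(OC)cc4O[C@@]3(C)CC[C@H]3[C@@H](CC3(C)C)C3(C21)OCCO3 | intermediate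
38 | (Z)-C6=C7 cyclononene, C8 ketal | C1COC2(O1)/C=C\[C@@H]1[C@H](c3ccccc3)c3c(OC)cc(OC)cc3O[C@@]1(C)CC[C@H]1[C@H]2CC1(C)C | intermediate
39 | saturated C8 ketal | C1COC2(O1)CC[C@@H]1[C@H](c3ccccc3)c3c(OC)cc(OC)cc3O[C@@]1(C)CC[C@H]1[C@H]2CC1(C)C | intermediate
40 | C8 ketone, 5,7-dimethoxy chroman | O=C1CC[C@@H]2[C@H](c3ccccc3)c3c(OC)cc(OC)cc3O[C@@]2(C)CC[C@H]2[C@H]1CC2(C)C | intermediate
41 | C8 ketone, 5,7-dihydroxy chroman | O=C1CC[C@@H]2[C@H](c3ccccc3)c3c(O)cc(O)cc3O[C@@]2(C)CC[C@H]2[C@H]1CC2(C)C | intermediate
42 | C8-methylidene diphenol (bis-deformyl psidial A) | C=C1CC[C@@H]2[C@H](c3ccccc3)c3c(O)cc(O)cc3O[C@@]2(C)CC[C@H]2[C@H]1CC2(C)C | intermediate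
43 | bis(dimethyliminium) dichloride (not isolated) | C=C1CC[C@@H]2[C@H](c3ccccc3)c3c(O)c(C=[N+](C)C)c(O)c(C=[N+](C)C)c3O[C@@]2(C)CC[C@H]2[C@H]1CC2(C)C.[Cl-].[Cl-] | intermediate
44 | psidial A | C=C1CC[C@@H]2[C@H](c3ccccc3)c3c(O)c(C=O)c(O)c(C=O)c3O[C@@]2(C)CC[C@H]2[C@H]1CC2(C)C | target

**Totals**
Total step count: 26. Longest linear sequence: 20 steps (steps 7–12, then 13–26).

**Steps most likely to fail**

1. Step 13 (alkynylation at C4). What may go wrong: the oxocarbenium ion loses H-5 to give the endocyclic enol ether, which scrambles C5 or ends in elimination, and alkynyl transfer to a fully substituted carbon is too slow or not face-selective enough. The fallback forms the O–C4 bond last by a Nicholas cyclisation. Setting out from lactone 7, MeLi (1.05 equiv, THF, −78 °C) should give the lactol (3S,4R)-3-[(benzyloxy)methyl]-5,7-dimethoxy-2-methyl-4-phenylchroman-2-ol F1. Its open hydroxy-ketone form should add lithium acetylide 22 (CeCl3, THF, −78 °C) to give the phenol tertiary propargylic alcohol F2, as a C4 mixture that does not matter. Co2(CO)8 (CH2Cl2, rt) should give the hexacarbonyldicobalt complex F3. BF3·OEt2 (CH2Cl2, −40 °C) should ionise the alcohol to the cobalt-stabilised propargylic cation, which the phenol oxygen captures in a 6-exo closure that places the bulky cluster equatorial, anti to the C5 and C1' substituents, giving the complexed chromane F4. Me3NO (acetone, rt) should release the alkyne, and the route is rejoined at 25.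

2. Step 19 (closure of the ten-membered thioether). What may go wrong: the neopentyl-type thiolate attacks the β-branched C6 mesylate slowly, so intermolecular alkylation, disulfide formation and E2 loss of the mesylate compete with ring closure. The fallback closes a larger ring through an S–S bond and then removes one sulfur atom. Setting out from 31, potassium thioacetate (DMF, 50 °C) should displace the C6 mesylate to give the C6,C7-bis(thioacetate) F5. K2CO3/MeOH followed by I2 at high dilution should give the eleven-membered cyclic disulfide F6. P(NEt2)3 (benzene, 80 °C) should extrude one sulfur atom by thiolate displacement at C6 of the S-phosphonium intermediate, and the route is rejoined at sulfide 33.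

3. Step 21 (key step). What may go wrong: bromination on the alumina surface is slower than side reactions of the α-sulfonyl carbanions (double bromination at the more acidic C7, or ketal opening to a vinyl sulfone that hydroxide then attacks), so the episulfone is not reached cleanly. The fallback installs the halogen before the sulfone exists and runs the same rearrangement with a non-nucleophilic base. Setting out from sulfide 33, N-chlorosuccinimide (CCl4, 0 °C) should give the α-chloro sulfide F7 (chlorine at C6; the C7 regioisomer would serve equally). m-CPBA (CH2Cl2, 0 °C) should give the α-chloro sulfone F8. KOt-Bu (THF, −78 → 0 °C) should then effect the 1,3-elimination and SO2 loss, rejoining the route at 38.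

**Further compounds**
F1 | step 13 | (3S,4R)-3-[(benzyloxy)methyl]-5,7-dimethoxy-2-methyl-4-phenylchroman-2-ol (lactol) | CC1(O)[C@H](COCc2ccccc2)[C@H](c2ccccc2)c2c(OC)cc(OC)cc2O1
F2 | step 13 | ring-opened phenol tertiary propargylic alcohol (C4 epimers) | CC(O)(C#C[C@H]1[C@H](C(=C)COCc2ccccc2)CC1(C)C)[C@H](COCc1ccccc1)[C@H](c1ccccc1)c1c(O)cc(OC)cc1OC
F3 | step 13 | hexacarbonyldicobalt complex of F2 | CC(O)(C#C[C@H]1[C@H](C(=C)COCc2ccccc2)CC1(C)C)[C@H](COCc1ccccc1)[C@H](c1ccccc1)c1c(O)cc(OC)cc1OC.[Co].[Co].[C-]#[O+].[C-]#[O+].[C-]#[O+].[C-]#[O+].[C-]#[O+].[C-]#[O+]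
F4 | step 13 | hexacarbonyldicobalt complex of 25 | O(Cc1ccccc1)C[C@@H]1[C@H](c2ccccc2)c2c(OC)cc(OC)cc2O[C@@]1(C)C#C[C@H]1[C@H](C(=C)COCc2ccccc2)CC1(C)C.[Co].[Co].[C-]#[O+].[C-]#[O+].[C-]#[O+].[C-]#[O+].[C-]#[O+].[C-]#[O+]
F5 | step 19 | C6,C7-bis(thioacetate), C8 ketal | CC(=O)SC[C@@H]1[C@H](c2ccccc2)c2c(OC)cc(OC)cc2O[C@@]1(C)CC[C@H]1[C@H](C2(CSC(C)=O)OCCO2)CC1(C)C
F6 | step 19 | eleven-membered cyclic disulfide, C8 ketal | S1SC[C@@H]2[C@H](c3ccccc3)c3c(OC)cc(OC)cc3O[C@@]2(C)CC[C@H]2[C@@H](CC2(C)C)C2(C1)OCCO2
F7 | step 21 | α-chloro sulfide (Cl at C6) | S1C(Cl)[C@@H]2[C@H](c3ccccc3)c3c(OC)cc(OC)cc3O[C@@]2(C)CC[C@H]2[C@@H](CC2(C)C)C2(C1)OCCO2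
F8 | step 21 | α-chloro sulfone (Cl at C6) | O=S1(=O)C(Cl)[C@@H]2[C@H](c3ccccc3)c3c(OC)cc(OC)cc3O[C@@]2(C)CC[C@H]2[C@@H](CC2(C)C)C2(C1)OCCO2
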